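**Two charges.** In the flask, which is the grey run followed further, the free catalyst charged is 2.6 mol% of the starting material and the impurity 1.60% of it, a margin of 1.00% if the two cancel one for one, as assumed here; in the blue run, with half the starting material and the same impurity, the impurity stands 0.600% above the catalyst.

all flasks: free catalyst 2.6 mol%; impurity 0.16 mM
- grey: starting material 10 mM; reagent 2.5 equiv; second substrate 5 equiv (fed, over 40 s); the very flask that is asked about, followed so far
- blue: starting material 5 mM; reagent 2.5 equiv; second substrate 5 equiv (fed, over 40 s); run made earlier
- flask: starting material 10 mM; reagent 2.50 equiv; second substrate 5.00 equiv (fed, over 40 s); time 15 min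

- grey (time / min: target / %, uncatalysed product / %, starting material / %): 1.00: 98, 2, 4; 2.00: 95, 3, 1; 3.00: 97, 5, 0; 4.00: 96, 6, 0; 5.00: 99, 5, 2; 6.00: 93, 3, 0; 8.00: 94, 4, 2
- blue (time / min: target / %, uncatalysed product / %, starting material / %): 0.833: 2, 38, 57; 2.50: 0, 71, 31; 4.00: 4, 82, 16; 6.00: 4, 94, 4; 10.0: 1, 100, 1; 12.0: 2, 99, 3; 15.0: 3, 100, 3

(standard deviation of a reading: 2 percentage points)

1. the state of affairs at 15 min: stopped, and by what, or still going (no working catalyst is left / it is still moving / all of the starting material has reacted / forward and back rates have come level)
2. amount of target at 15 min, in percent of the starting material charged
3. amount of uncatalysed product at 15 min, in percent of the starting material charged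

- the reaction counts as stopped when no species that holds the starting material changes by six tenths of a point or more over the second half of the time

**The split.** Target and uncatalysed product both draw on the starting material, so while the free catalyst holds steady, dividing one rate by the other removes time, and the ratio of the summed amounts can then stand in for the ratio of the rates. The grey readings give 24.0 for this split, the amount of target over the amount of uncatalysed product, taken here as a reading of the rate ratio in the grey run. The blue readings give 0.0274 for the same ratio of amounts, which is not taken as a rate ratio, since the free catalyst of the blue run is not assumed steady.

**First instants.** By this reckoning the impurity leaves 38.5% of the flask's catalyst working, while the second substrate, which no reading follows, is fed over 40 s. At 1.00 min the grey run reads 4% of starting material, less than the 57% of the blue run at 0.833 min.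

**Middle and end.** From 3.00 min to 8.00 min the grey starting material reads between 0% and 2%, with a scatter of 2 percentage points, so the split has nothing further to divide. The flask should stop with 96.0% of target and 4.00% of uncatalysed product.

**The check.** The forecast says all of the starting material has reacted, with 95.7% of target and 4.3% of uncatalysed product, 0.3 points above the reckoning here, on the ground that "With no starting material left, nothing further forms". The flask gives all of the starting material has reacted, with 95.7% of target and 3.85% of uncatalysed product.

    free catalyst + impurity → spent catalyst (k = 2.63 × 10⁵ M⁻¹ s⁻¹)
    starting material + reagent + free catalyst → free catalyst + target (k = 2.07 × 10⁵ M⁻² s⁻¹)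
    starting material + reagent → uncatalysed product (k = 0.849 M⁻¹ s⁻¹)
    second substrate + reagent + free catalyst → free catalyst + second product (k = 82500 M⁻² s⁻¹)

**The comparison.** At 0.235 min the step to target uses starting material 24 times as fast as the step to uncatalysed product, a rate ratio beside the split of 24.0 read from the grey amounts. With 38.5% of the catalyst free at 15.0 min, the final amounts of the flask divide to 24.9.

**Second flask.** In the neighbour with 0.40 mM of impurity, the impurity stands 1.40% of the starting material above the catalyst, on the blue side of the margin, so the split of 24.0 gives way to the blue ratio of amounts, 0.0274, which as an estimate means 97.3% of uncatalysed product. That neighbour computes to 98.0% of uncatalysed product and 2.04% of target.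

(The earlier runs and the new flask were generated by integration with constants of no real substance.)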